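The seven-membered ring is cut at both ends of its C9–C10 two-carbon bridge (daucane numbering), so that C1–C10 and C8–C9 arise together from one vinyl reagent. A tertiary C1 radical, released from a trifluoroborate on a preformed cyclopentane (ring A), adds to vinyltriphenylphosphonium bromide; reduction gives an ylide that closes onto a C8 methyl ketone by Wittig olefination. The step exploits that C10 is an unsubstituted CH2 flanked by the quaternary angular carbon C1, and that C8–C9 is an oxirane bond best made as an alkene. The precursor is monocyclic: ring A with BF3K at C1, the C4 aryl ester and a C5 β-alkoxy ketone chain.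

Key step: step 7

Remark: atoms are numbered as in daucane (C1 angular methyl-bearing quaternary carbon; C2, C3 the CH2 groups of ring A; C4 the carbon bearing isopropyl and the ester oxygen; C5 ring-fusion CH; C6 CHOH; C7 CH2; C8 methyl-bearing oxirane carbon; C9 oxirane CH; C10 the CH2 between C9 and C1). The aryl ester is taken to sit on the tertiary C4 oxygen exactly as drawn, so the target is (1R,4R,5S,6S,8R,9S).
Abbreviations: Bpin = 4,4,5,5-tetramethyl-1,3,2-dioxaborolan-2-yl; BOM = benzyloxymethyl.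

Step 1
Reactants: 1 ethyl 2-(2-methyl-1,3-dioxolan-2-yl)acetate (fructone)
Product: 2 2-(2-methyl-1,3-dioxolan-2-yl)acetaldehyde
Conditions: iBu2AlH (DIBAL-H), CH2Cl2, −78 °C; Rochelle salt work-up
Reagents that add atoms: none
Why: DIBAL-H partial reduction of an ester at −78 °C stops at the aluminium hemiacetal, which collapses to the aldehyde only on work-up, and the ketal is inert.

Step 2
Reactants: 3 3-methylcyclopent-2-en-1-one; 2 2-(2-methyl-1,3-dioxolan-2-yl)acetaldehyde
Product: 5 (2S,3R)-2-[(1S)-1-hydroxy-2-(2-methyl-1,3-dioxolan-2-yl)ethyl]-3-methyl-3-(Bpin)cyclopentan-1-one, via enol borate 4 (not isolated)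
Conditions: [Cu(MeCN)4]PF6 (10 mol %), QuinoxP* (enantiomer giving the 3R boronate, 12 mol %), LiOtBu (15 mol %), B2pin2, DMSO, rt; then 2, rt; aq. NH4Cl
Reagents that add atoms: bis(pinacolato)diboron CC1(C)OB(OC1(C)C)B1OC(C)(C)C(C)(C)O1; aldehyde 2 CC1(CC=O)OCCO1
Why: Copper-catalysed enantioselective conjugate borylation of the β-methyl enone sets the tertiary C–B centre (3R, ligand control) and leaves a regiodefined ring enol borate, whose aldol addition through a closed chair (Zimmerman–Traxler) transition state should take place on the ring face anti to the bulky Bpin group (2S) and, the cyclic enolate being E-configured, give the anti carbinol (1'S), the minor diastereomers being removed by chromatography.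

Step 3
Reactants: 5 (2S,3R)-2-[(1S)-1-hydroxy-2-(2-methyl-1,3-dioxolan-2-yl)ethyl]-3-methyl-3-(Bpin)cyclopentan-1-one
Product: 6 (2S,3R)-2-{(1S)-1-[(benzyloxy)methoxy]-2-(2-methyl-1,3-dioxolan-2-yl)ethyl}-3-methyl-3-(Bpin)cyclopentan-1-one
Conditions: BOMCl, iPr2NEt, Bu4NI (cat.), CH2Cl2, 0 °C to rt
Reagents that add atoms: benzyl chloromethyl ether ClCOCc1ccccc1
Why: Williamson-type O-alkylation with the reactive chloromethyl ether under a hindered amine base protects the carbinol as its BOM acetal without retro-aldol cleavage or β-elimination and without touching a stereocentre.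

Step 4
Reactants: 6 (2S,3R)-2-{(1S)-1-[(benzyloxy)methoxy]-2-(2-methyl-1,3-dioxolan-2-yl)ethyl}-3-methyl-3-(Bpin)cyclopentan-1-one; 7 isopropylmagnesium chloride; 8 4-(benzyloxy)benzoyl chloride
Product: 10 (1R,2S,3R)-2-{(1S)-1-[(benzyloxy)methoxy]-2-(2-methyl-1,3-dioxolan-2-yl)ethyl}-3-methyl-1-(propan-2-yl)-3-(Bpin)cyclopentyl 4-(benzyloxy)benzoate, via chloromagnesium alkoxide 9 (not isolated)
Conditions: 7, LaCl3·2LiCl (0.3 equiv), THF, 0 °C; then 8, DMAP (cat.), 0 °C to rt
Reagents that add atoms: isopropylmagnesium chloride (7) CC(C)[Mg]Cl; 4-(benzyloxy)benzoyl chloride (8) O=C(Cl)c1ccc(OCc2ccccc2)cc1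
Why: Lanthanum-promoted Grignard 1,2-addition suppresses enolisation and β-hydride reduction of the hindered cyclopentanone and should deliver isopropyl to the ring face anti to the adjacent C2 side chain, so that the new C–O bond is cis to that side chain (1R), after which the tertiary alkoxide is O-acylated in the same flask by the aroyl chloride (nucleophilic acyl substitution) while the hindered tertiary Bpin is not attacked by the Grignard reagent.

Step 5
Reactants: 10 (1R,2S,3R)-2-{(1S)-1-[(benzyloxy)methoxy]-2-(2-methyl-1,3-dioxolan-2-yl)ethyl}-3-methyl-1-(propan-2-yl)-3-(Bpin)cyclopentyl 4-(benzyloxy)benzoate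
Product: 11 (1R,2S,3R)-2-{(1S)-1-[(benzyloxy)methoxy]-3-oxobutyl}-3-methyl-1-(propan-2-yl)-3-(Bpin)cyclopentyl 4-(benzyloxy)benzoate
Conditions: PPTS (cat.), acetone/H2O (10:1), 50 °C
Reagents that add atoms: water O
Why: Mild acid-catalysed ketal hydrolysis with PPTS frees the methyl ketone while the BOM acetal, the benzyl ether, the hindered tertiary ester and the pinacol boronate are left intact and no stereocentre is touched.

Step 6
Reactants: 11 (1R,2S,3R)-2-{(1S)-1-[(benzyloxy)methoxy]-3-oxobutyl}-3-methyl-1-(propan-2-yl)-3-(Bpin)cyclopentyl 4-(benzyloxy)benzoate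
Product: 12 potassium [(1R,2S,3R)-3-{[4-(benzyloxy)benzoyl]oxy}-2-{(1S)-1-[(benzyloxy)methoxy]-3-oxobutyl}-1-methyl-3-(propan-2-yl)cyclopentyl]trifluoroborate
Conditions: KHF2 (aq., 4.5 equiv), MeOH, rt; extraction of the salt into acetone
Reagents that add atoms: potassium hydrogen difluoride (KHF2) F.[F-].[K+]
Why: Ligand exchange at boron with KHF2 converts the pinacol boronate into the tertiary alkyltrifluoroborate, an easily oxidised radical precursor, with the carbon framework and all stereocentres untouched.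

Step 7
Reactants: 12 potassium [(1R,2S,3R)-3-{[4-(benzyloxy)benzoyl]oxy}-2-{(1S)-1-[(benzyloxy)methoxy]-3-oxobutyl}-1-methyl-3-(propan-2-yl)cyclopentyl]trifluoroborate; 13 triphenyl(vinyl)phosphonium bromide
Product: 15 (1R,4R,5S,6S)-6-[(benzyloxy)methoxy]dauc-8-en-4-yl 4-(benzyloxy)benzoate, via phosphorus ylide 14 (not isolated)
Conditions: 13 (1.5 equiv), 4CzIPN (5 mol %), 2,6-lutidine, dry degassed DMSO (0.2 M), blue LEDs, rt; then 50 °C in the dark
Reagents that add atoms: triphenyl(vinyl)phosphonium bromide (13) C=C[P+](c1ccccc1)(c1ccccc1)c1ccccc1.[Br-]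
Why: Proposed new method: photoexcited 4CzIPN oxidises the tertiary trifluoroborate to the C1 radical (loss of BF3), which adds to the terminal carbon of the vinylphosphonium salt to make C1–C10; the α-phosphonio radical is reduced by the photocatalyst radical anion to ylide 14 (redox-neutral radical–polar crossover), and this ylide undergoes intramolecular Wittig olefination with the C8 methyl ketone to make C8=C9. The closest known reaction types are the photoredox conjunctive olefination of alkyl radicals, vinylphosphonium salts and carbonyl compounds, photoredox Giese additions of alkyltrifluoroborates, and the Schweizer (vinylphosphonium) annulation. The seven-membered ring is closed by carbonyl olefination, a 7-exo-trig attack of the ylide carbon C9 on the C8 carbonyl followed by collapse of the oxaphosphetane, which can only give the endocyclic Z alkene. The new quaternary stereocentre C1 is controlled by the adjacent C5 stereocentre: the planar radical is attacked on the face anti to the large C5 side chain, which puts C10 trans to C6 (trans ring fusion, 1R) whatever the earlier configuration at the boron-bearing carbon. The step needs radical addition to outrun 1,5-hydrogen transfer (high concentration of acceptor) and needs the ylide to choose the unhindered methyl ketone over the hindered tertiary aryl ester and over excess vinylphosphonium salt; 2,6-lutidine traps BF3 and proton sources are excluded so that the ylide is not quenched.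

Step 8
Reactants: 15 (1R,4R,5S,6S)-6-[(benzyloxy)methoxy]dauc-8-en-4-yl 4-(benzyloxy)benzoate
Product: 16 (1R,4R,5S,6S,8R,9S)-6-[(benzyloxy)methoxy]-8,9-epoxydaucan-4-yl 4-(benzyloxy)benzoate
Conditions: dimethyldioxirane (acetone solution), CH2Cl2, 0 °C
Reagents that add atoms: dimethyldioxirane CC1(C)OO1
Why: Concerted oxygen transfer from neutral dimethyldioxirane to the trisubstituted alkene should take place on the α face, because the axial angular methyl on C1 shields the β face at C9 while the equatorial C6 substituent leaves the α face open, which gives the 8R,9S oxirane without any acid that could open it.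

Step 9
Reactants: 16 (1R,4R,5S,6S,8R,9S)-6-[(benzyloxy)methoxy]-8,9-epoxydaucan-4-yl 4-(benzyloxy)benzoate
Product: 17 (1R,4R,5S,6S,8R,9S)-8,9-epoxy-6-hydroxydaucan-4-yl 4-hydroxybenzoate (target)
Conditions: H2 (1 atm), Pd(OH)2/C, EtOAc, rt
Reagents that add atoms: none
Why: Neutral catalytic hydrogenolysis cleaves the benzyl aryl ether and the BOM acetal (whose hemiacetal loses formaldehyde) without touching the unactivated trisubstituted epoxide or the ester, and its non-basic medium avoids 1,3-acyl migration from the tertiary to the secondary oxygen.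

Compound list
1 | ethyl 2-(2-methyl-1,3-dioxolan-2-yl)acetate (fructone) | CCOC(=O)CC1(C)OCCO1 | starting material
2 | 2-(2-methyl-1,3-dioxolan-2-yl)acetaldehyde | CC1(CC=O)OCCO1 | intermediate
3 | 3-methylcyclopent-2-en-1-one | CC1=CC(=O)CC1 | starting material
4 | enol borate, 2-{[(3R)-3-methyl-3-(Bpin)cyclopent-1-en-1-yl]oxy}-4,4,5,5-tetramethyl-1,3,2-dioxaborolane | C[C@]1(B2OC(C)(C)C(C)(C)O2)CCC(OB2OC(C)(C)C(C)(C)O2)=C1 | intermediate
5 | (2S,3R)-2-[(1S)-1-hydroxy-2-(2-methyl-1,3-dioxolan-2-yl)ethyl]-3-methyl-3-(Bpin)cyclopentan-1-one | O=C1CC[C@](C)(B2OC(C)(C)C(C)(C)O2)[C@H]1[C@@H](O)CC1(C)OCCO1 | intermediate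
6 | (2S,3R)-2-{(1S)-1-[(benzyloxy)methoxy]-2-(2-methyl-1,3-dioxolan-2-yl)ethyl}-3-methyl-3-(Bpin)cyclopentan-1-one | O=C1CC[C@](C)(B2OC(C)(C)C(C)(C)O2)[C@H]1[C@@H](OCOCc1ccccc1)CC1(C)OCCO1 | intermediate
7 | isopropylmagnesium chloride | CC(C)[Mg]Cl | starting material
8 | 4-(benzyloxy)benzoyl chloride | O=C(Cl)c1ccc(OCc2ccccc2)cc1 | starting material
9 | chloromagnesium alkoxide of (1R,2S,3R)-2-{(1S)-1-[(benzyloxy)methoxy]-2-(2-methyl-1,3-dioxolan-2-yl)ethyl}-3-methyl-1-(propan-2-yl)-3-(Bpin)cyclopentan-1-ol | CC(C)[C@]1(O[Mg]Cl)CC[C@](C)(B2OC(C)(C)C(C)(C)O2)[C@H]1[C@@H](OCOCc1ccccc1)CC1(C)OCCO1 | intermediate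
10 | (1R,2S,3R)-2-{(1S)-1-[(benzyloxy)methoxy]-2-(2-methyl-1,3-dioxolan-2-yl)ethyl}-3-methyl-1-(propan-2-yl)-3-(Bpin)cyclopentyl 4-(benzyloxy)benzoate | CC(C)[C@]1(OC(=O)c2ccc(OCc3ccccc3)cc2)CC[C@](C)(B2OC(C)(C)C(C)(C)O2)[C@H]1[C@@H](OCOCc1ccccc1)CC1(C)OCCO1 | intermediate
11 | (1R,2S,3R)-2-{(1S)-1-[(benzyloxy)methoxy]-3-oxobutyl}-3-methyl-1-(propan-2-yl)-3-(Bpin)cyclopentyl 4-(benzyloxy)benzoate | CC(C)[C@]1(OC(=O)c2ccc(OCc3ccccc3)cc2)CC[C@](C)(B2OC(C)(C)C(C)(C)O2)[C@H]1[C@@H](OCOCc1ccccc1)CC(C)=O | intermediate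
12 | potassium [(1R,2S,3R)-3-{[4-(benzyloxy)benzoyl]oxy}-2-{(1S)-1-[(benzyloxy)methoxy]-3-oxobutyl}-1-methyl-3-(propan-2-yl)cyclopentyl]trifluoroborate | CC(C)[C@]1(OC(=O)c2ccc(OCc3ccccc3)cc2)CC[C@](C)([B-](F)(F)F)[C@H]1[C@@H](OCOCc1ccccc1)CC(C)=O.[K+] | intermediate
13 | triphenyl(vinyl)phosphonium bromide | C=C[P+](c1ccccc1)(c1ccccc1)c1ccccc1.[Br-] | starting material
14 | ylide, {2-[(1R,2S,3R)-3-{[4-(benzyloxy)benzoyl]oxy}-2-{(1S)-1-[(benzyloxy)methoxy]-3-oxobutyl}-1-methyl-3-(propan-2-yl)cyclopentyl]ethylidene}(triphenyl)phosphorane | CC(C)[C@]1(OC(=O)c2ccc(OCc3ccccc3)cc2)CC[C@](C)(CC=P(c2ccccc2)(c2ccccc2)c2ccccc2)[C@H]1[C@@H](OCOCc1ccccc1)CC(C)=O | intermediate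
15 | (1R,4R,5S,6S)-6-[(benzyloxy)methoxy]dauc-8-en-4-yl 4-(benzyloxy)benzoate (trans-fused hydroazulene with C8=C9) | CC(C)[C@]1(OC(=O)c2ccc(OCc3ccccc3)cc2)CC[C@]2(C)CC=C(C)C[C@H](OCOCc3ccccc3)[C@H]21 | intermediate
16 | (1R,4R,5S,6S,8R,9S)-6-[(benzyloxy)methoxy]-8,9-epoxydaucan-4-yl 4-(benzyloxy)benzoate | CC(C)[C@]1(OC(=O)c2ccc(OCc3ccccc3)cc2)CC[C@]2(C)C[C@@H]3O[C@]3(C)C[C@H](OCOCc3ccccc3)[C@H]21 | intermediate
17 | (1R,4R,5S,6S,8R,9S)-8,9-epoxy-6-hydroxydaucan-4-yl 4-hydroxybenzoate | CC(C)[C@]1(OC(=O)c2ccc(O)cc2)CC[C@]2(C)C[C@@H]3O[C@]3(C)C[C@H](O)[C@H]21 | target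

Total step count: 9. Longest linear sequence: 9 steps (1 to 2 to 5 to 6 to 10 to 11 to 12 to 15 to 16 to 17).

Steps most likely to fail

Step 7 (Proposed new method). The ylide may be protonated, or may add to a second molecule of vinylphosphonium salt, faster than it closes the seven-membered ring; the tertiary radical may also undergo 1,5-hydrogen transfer or add on the wrong face. The fallback uses known chemistry and makes the two bonds in separate operations. It sets out from 12: photoredox radical allylation with allyl phenyl sulfone (4CzIPN, 2,6-lutidine, blue LEDs) should give the C1-allyl ketone (1R,2S,3R)-2-{(1S)-1-[(benzyloxy)methoxy]-3-oxobutyl}-3-methyl-1-(propan-2-yl)-3-(prop-2-en-1-yl)cyclopentyl 4-(benzyloxy)benzoate F1, with the same anti facial control. Wittig methylenation of the methyl ketone (Ph3PCH3Br, KOtBu, THF, 0 °C) gives the diene (1R,2S,3R)-2-{(1S)-1-[(benzyloxy)methoxy]-3-methylbut-3-en-1-yl}-3-methyl-1-(propan-2-yl)-3-(prop-2-en-1-yl)cyclopentyl 4-(benzyloxy)benzoate F2. Ring-closing metathesis (second-generation Hoveyda–Grubbs catalyst, toluene, 80 °C) then closes the trisubstituted cycloheptene, and the route is rejoined at 15.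

Step 2. Simple diastereoselection (syn against anti) in the aldol addition of the enol borate may be low, and the copper–boryl species may add to the aldehyde. The fallback replaces kinetic control by thermodynamic control. It sets out from 3 and 2 under the same conditions; the unwanted carbinol epimer (2S,3R)-2-[(1R)-1-hydroxy-2-(2-methyl-1,3-dioxolan-2-yl)ethyl]-3-methyl-3-(Bpin)cyclopentan-1-one F3 is separated and converted with tBuMgCl (1 equiv, THF, 0 °C to rt) into its chelated magnesium aldolate. This equilibrates by retro-aldol and re-addition through the same regiodefined enolate toward the more stable anti aldolate, and NH4Cl quench returns 5.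

Step 4. β-Hydride reduction or enolisation of the hindered ketone may compete with addition, and acylation of the tertiary alkoxide may stall. The fallback sets out from 6: isopropenylmagnesium bromide with CeCl3 (THF, −78 °C), a nucleophile that cannot deliver hydride, gives the allylic alcohol (1S,2S,3R)-2-{(1S)-1-[(benzyloxy)methoxy]-2-(2-methyl-1,3-dioxolan-2-yl)ethyl}-3-methyl-1-(prop-1-en-2-yl)-3-(Bpin)cyclopentan-1-ol F4. Its potassium alkoxide (KHMDS, THF, −78 °C) is acylated with 8 to give the ester (1S,2S,3R)-2-{(1S)-1-[(benzyloxy)methoxy]-2-(2-methyl-1,3-dioxolan-2-yl)ethyl}-3-methyl-1-(prop-1-en-2-yl)-3-(Bpin)cyclopentyl 4-(benzyloxy)benzoate F5. Hydrogenation of the 1,1-disubstituted alkene with [Ir(cod)(PCy3)(py)]PF6 and H2 in CH2Cl2, which leaves the benzyl ethers intact, rejoins the route at 10.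

Further compounds
F1 | step 7 | (1R,2S,3R)-2-{(1S)-1-[(benzyloxy)methoxy]-3-oxobutyl}-3-methyl-1-(propan-2-yl)-3-(prop-2-en-1-yl)cyclopentyl 4-(benzyloxy)benzoate | CC(C)[C@]1(OC(=O)c2ccc(OCc3ccccc3)cc2)CC[C@](C)(CC=C)[C@H]1[C@@H](OCOCc1ccccc1)CC(C)=O
F2 | step 7 | (1R,2S,3R)-2-{(1S)-1-[(benzyloxy)methoxy]-3-methylbut-3-en-1-yl}-3-methyl-1-(propan-2-yl)-3-(prop-2-en-1-yl)cyclopentyl 4-(benzyloxy)benzoate | CC(C)[C@]1(OC(=O)c2ccc(OCc3ccccc3)cc2)CC[C@](C)(CC=C)[C@H]1[C@@H](OCOCc1ccccc1)CC(C)=C
F3 | step 2 | (2S,3R)-2-[(1R)-1-hydroxy-2-(2-methyl-1,3-dioxolan-2-yl)ethyl]-3-methyl-3-(Bpin)cyclopentan-1-one | O=C1CC[C@](C)(B2OC(C)(C)C(C)(C)O2)[C@H]1[C@H](O)CC1(C)OCCO1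
F4 | step 4 | (1S,2S,3R)-2-{(1S)-1-[(benzyloxy)methoxy]-2-(2-methyl-1,3-dioxolan-2-yl)ethyl}-3-methyl-1-(prop-1-en-2-yl)-3-(Bpin)cyclopentan-1-ol | CC(=C)[C@]1(O)CC[C@](C)(B2OC(C)(C)C(C)(C)O2)[C@H]1[C@@H](OCOCc1ccccc1)CC1(C)OCCO1
F5 | step 4 | (1S,2S,3R)-2-{(1S)-1-[(benzyloxy)methoxy]-2-(2-methyl-1,3-dioxolan-2-yl)ethyl}-3-methyl-1-(prop-1-en-2-yl)-3-(Bpin)cyclopentyl 4-(benzyloxy)benzoate | CC(=C)[C@]1(OC(=O)c2ccc(OCc3ccccc3)cc2)CC[C@](C)(B2OC(C)(C)C(C)(C)O2)[C@H]1[C@@H](OCOCc1ccccc1)CC1(C)OCCO1
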